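**Retrosynthetic overview**
1. Target 37 ⇐ hydrogenolysis of three aryl benzyl ethers and hydrolysis of one acetonide (36, 35).
2. 35 ⇐ C3–CH2 bond: trans-selective benzylation of the lithium enolate of hydroxy lactone 17 (fragment A) with benzylic bromide 34 (fragment B).
3. 17 ⇐ key step on bis(diazo) ester 10: two dirhodium-carbene C–H insertions in one flask close first the γ-lactone (sets C4), then the dihydrobenzofuran (sets C2). C3 is then epimerised to trans and the carboxyl group reduced.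
4. 10 ⇐ dihydroconiferyl alcohol, 4-(benzyloxy)-3-methoxybenzyl chloride and ethyl diazoacetate.
5. 34 ⇐ magnesium-catalysed anti-aldol of arylacetyl oxazolidinone 26 (from methyl vanillate) with O-benzylvanillin. A temporary 1,3-dioxane is the only other ring formed.

Assumption: the sense of induction of Rh2(4R-MPPIM)4, Rh2(R-PTTL)4 and (S)-4-benzyl-2-oxazolidinone is taken from their closest reported uses; if a first run shows the opposite sense, the mirror-image catalyst or auxiliary is used with no other change.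

Ligands: MPPIM = methyl 2-oxo-1-(3-phenylpropanoyl)imidazolidine-4-carboxylate; PTTL = N-phthaloyl-tert-leucinate.

**Fragment A**

Step 1
Reactants: 1 3-(4-hydroxy-3-methoxyphenyl)propan-1-ol; 2 N-iodosuccinimide; 3 4-(benzyloxy)-3-methoxybenzyl chloride
Product: 5 3-[4-{[4-(benzyloxy)-3-methoxyphenyl]methoxy}-3-iodo-5-methoxyphenyl]propan-1-ol, via iodophenol 4 (not isolated)
Conditions: 2 (1.05 equiv), DMF, 0 °C to rt; then K2CO3 (3.5 equiv), 3 (2.2 equiv), 60 °C
Reagents that add atoms: N-iodosuccinimide, O=C1CCC(=O)N1I; 4-(benzyloxy)-3-methoxybenzyl chloride, COc1cc(CCl)ccc1OCc1ccccc1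
Why: Electrophilic iodination takes the only free position ortho to the phenol OH, and the phenoxide is then O-benzylated far faster than the aliphatic alcohol (Williamson ether synthesis); no stereocenter.

Step 2
Reactants: 5 aryl iodide; 6 ethyl diazoacetate
Product: 7 ethyl 2-[2-{[4-(benzyloxy)-3-methoxyphenyl]methoxy}-5-(3-hydroxypropyl)-3-methoxyphenyl]-2-diazoacetate
Conditions: 6 (1.5 equiv), Pd(PPh3)4 (5 mol%), Ag2CO3 (0.5 equiv), Et3N (1.3 equiv), toluene, rt
Reagents that add atoms: ethyl diazoacetate, CCOC(=O)C=[N+]=[N-]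
Why: Palladium-catalysed C–H arylation of the diazo ester (oxidative addition, silver-assisted metalation of the diazo carbon, reductive elimination) keeps the diazo group and tolerates the free alcohol; no stereocenter.

Step 3
Reactants: 7 aryl diazoacetate; 8 glyoxylic acid chloride p-toluenesulfonylhydrazone
Product: 10 3-[4-{[4-(benzyloxy)-3-methoxyphenyl]methoxy}-3-(1-diazo-2-ethoxy-2-oxoethyl)-5-methoxyphenyl]propyl 2-diazoacetate, via tosylhydrazone ester 9 (not isolated)
Conditions: 8 (1.5 equiv), PhNMe2, CH2Cl2, 0 °C; then Et3N (4 equiv), 0 °C to rt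
Reagents that add atoms: glyoxylic acid chloride p-toluenesulfonylhydrazone, Cc1ccc(cc1)S(=O)(=O)NN=CC(Cl)=O
Why: O-acylation of the primary alcohol followed by base-induced loss of p-toluenesulfinate gives the diazoacetate (Corey–Myers diazoacetylation) under conditions that leave the aryl diazoacetate intact; no stereocenter.

Step 4 (key step)
Reactants: 10 bis(diazo) ester
Product: 12 ethyl (2S,3R)-2-[4-(benzyloxy)-3-methoxyphenyl]-7-methoxy-5-{[(3R)-5-oxooxolan-3-yl]methyl}-2,3-dihydro-1-benzofuran-3-carboxylate (2,3-cis), via lactone diazoester 11 (not isolated)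
Conditions: Rh2(4R-MPPIM)4 (1 mol%), CH2Cl2, reflux, 10 added over 8 h; solvent exchanged to toluene in the same flask, −78 °C, Rh2(R-PTTL)4 (2 mol%), −78 to −50 °C
Reagents that add atoms: none
Why: Proposed new method: a one-flask relay of two known dirhodium-carbene C–H insertions, in which the electron-rich carboxamidate Rh2(4R-MPPIM)4 decomposes only the acceptor-only alkyl diazoacetate at 40 °C and inserts into the C–H bond two carbons from the ester oxygen (five-membered transition state, enantiotopic C–H chosen by the catalyst, sets lactone C4 as R), while the aryl diazoacetate, which carboxamidates do not turn over at this temperature, is then decomposed at −78 °C by the more electrophilic carboxylate Rh2(R-PTTL)4 and inserts into the adjacent benzylic O–CH2 bond (sets C2 as S, C3 cis); the closest known reactions are enantioselective lactone formation from 3-arylpropyl diazoacetates and cis-2-aryl-2,3-dihydrobenzofuran-3-carboxylate formation from 2-(benzyloxy)aryl diazoacetates.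

Step 5
Reactants: 12 cis ester lactone; 13 lithium hydroxide
Product: 16 (2S,3S)-2-[4-(benzyloxy)-3-methoxyphenyl]-7-methoxy-5-{[(3R)-5-oxooxolan-3-yl]methyl}-2,3-dihydro-1-benzofuran-3-carboxylic acid (2,3-trans), via trans ester 14 (not isolated), via dicarboxylate 15 (not isolated)
Conditions: NaOEt (0.3 equiv), EtOH, rt; then LiOH (4 equiv), THF/H2O, 40 °C; then 2 M HCl to pH 1, EtOAc, rt, 12 h
Reagents that add atoms: lithium hydroxide, [Li+].[OH-]
Why: Ethoxide epimerises the C3 ester centre to the more stable 2,3-trans isomer without touching C2 (ring opening by β-elimination would be a disfavoured 5-endo process), hydroxide saponifies ester and lactone, and acidification re-closes only the γ-lactone (thermodynamic epimerisation, saponification, lactonisation).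

Step 6
Reactants: 16 acid lactone
Product: 17 (4R)-4-{[(2S,3R)-2-[4-(benzyloxy)-3-methoxyphenyl]-3-(hydroxymethyl)-7-methoxy-2,3-dihydro-1-benzofuran-5-yl]methyl}oxolan-2-one
Conditions: BH3·THF (1.5 equiv), THF, 0 °C to rt; MeOH quench
Reagents that add atoms: none
Why: Borane reduces a carboxylic acid through its acyloxyborane much faster than a lactone (chemoselective borane reduction); no stereocenter is touched.

**Fragment B**

Step 7
Reactants: 18 methyl 4-hydroxy-3-methoxybenzoate; 2 N-iodosuccinimide; 19 benzyl bromide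
Product: 21 methyl 4-(benzyloxy)-3-iodo-5-methoxybenzoate, via iodophenol 20 (not isolated)
Conditions: 2 (1.05 equiv), CF3CO2H (10 mol%), DMF, rt; then K2CO3 (3.5 equiv), 19 (2.3 equiv), 60 °C
Reagents that add atoms: N-iodosuccinimide, O=C1CCC(=O)N1I; benzyl bromide, BrCc1ccccc1
Why: Iodination ortho to the phenol OH (the only activated free position) followed by Williamson O-benzylation in the same pot; no stereocenter.

Step 8
Reactants: 21 aryl iodide; 22 (2-tert-butoxy-2-oxoethyl)zinc bromide (commercial solution)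
Product: 23 methyl 4-(benzyloxy)-3-(2-tert-butoxy-2-oxoethyl)-5-methoxybenzoate
Conditions: 22 (1.5 equiv), Pd(dba)2 (2 mol%), XPhos (4 mol%), THF, 50 °C
Reagents that add atoms: (2-tert-butoxy-2-oxoethyl)zinc bromide, CC(C)(C)OC(=O)C[Zn]Br
Why: Negishi-type cross-coupling of a Reformatsky zinc enolate with the aryl iodide, to which the methyl benzoate is inert; no stereocenter.

Step 9
Reactants: 23 tert-butyl arylacetate; 24 (4S)-4-benzyl-1,3-oxazolidin-2-one
Product: 26 methyl 4-(benzyloxy)-3-{2-[(4S)-4-benzyl-2-oxo-1,3-oxazolidin-3-yl]-2-oxoethyl}-5-methoxybenzoate, via acid chloride 25 (not isolated)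
Conditions: SOCl2 (5 equiv), CH2Cl2, rt; evaporate; then 24 + n-BuLi (THF, −78 °C), add crude 25, −78 to 0 °C
Reagents that add atoms: (4S)-4-benzyl-1,3-oxazolidin-2-one, O=C1OC[C@H](Cc2ccccc2)N1
Why: Thionyl chloride converts a tert-butyl ester, but not a methyl ester, directly into the acid chloride, which N-acylates the lithiated oxazolidinone; the auxiliary stereocenter comes in with 24.

Step 10
Reactants: 26 N-arylacetyl oxazolidinone; 27 4-(benzyloxy)-3-methoxybenzaldehyde
Product: 29 methyl 4-(benzyloxy)-3-[(2R,3S)-1-[(4S)-4-benzyl-2-oxo-1,3-oxazolidin-3-yl]-3-[4-(benzyloxy)-3-methoxyphenyl]-3-hydroxy-1-oxopropan-2-yl]-5-methoxybenzoate, via silyl ether 28 (not isolated)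
Conditions: 27 (1.3 equiv), MgCl2 (20 mol%), Et3N (2 equiv), Me3SiCl (1.5 equiv), EtOAc, rt, 24 h; then 1 M HCl/THF, rt
Reagents that add atoms: 4-(benzyloxy)-3-methoxybenzaldehyde, COc1cc(C=O)ccc1OCc1ccccc1
Why: Evans magnesium-halide-catalysed anti-aldol reaction, in which the chelated Z-magnesium enolate is attacked on the face away from the auxiliary benzyl group and silylation of the aldolate drives turnover, giving the 2,3-anti adduct (2R,3S) and so both stereocenters of the open unit.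

Step 11
Reactants: 29 aldol adduct
Product: 30 (1S,2S)-1-[4-(benzyloxy)-3-methoxyphenyl]-2-[2-(benzyloxy)-5-(hydroxymethyl)-3-methoxyphenyl]propane-1,3-diol
Conditions: LiBH4 (4 equiv), MeOH (4 equiv), THF, 0 °C, then 45 °C
Reagents that add atoms: none
Why: Reductive cleavage of the N-acyl oxazolidinone by LiBH4, with the methyl benzoate reduced in the same pot on warming; the two stereocenters are not touched.

Step 12
Reactants: 30 triol; 31 2,2-dimethoxypropane
Product: 32 {4-(benzyloxy)-3-[(4S,5S)-4-[4-(benzyloxy)-3-methoxyphenyl]-2,2-dimethyl-1,3-dioxan-5-yl]-5-methoxyphenyl}methanol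
Conditions: 31 (5 equiv), PPTS (5 mol%), acetone, rt; aqueous NaHCO3 work-up
Reagents that add atoms: 2,2-dimethoxypropane, COC(C)(C)OC
Why: Thermodynamic acetonide formation selects the 1,3-diol (1,3-dioxane with both aryl groups equatorial) over the isolated benzylic alcohol (acetalisation); stereocenters unchanged.

Step 13
Reactants: 32 acetonide alcohol; 33 carbon tetrabromide
Product: 34 (4S,5S)-5-[2-(benzyloxy)-5-(bromomethyl)-3-methoxyphenyl]-4-[4-(benzyloxy)-3-methoxyphenyl]-2,2-dimethyl-1,3-dioxane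
Conditions: 33 (1.3 equiv), PPh3 (1.3 equiv), 2,6-lutidine (0.2 equiv), CH2Cl2, 0 °C
Reagents that add atoms: carbon tetrabromide, BrC(Br)(Br)Br
Why: Appel bromination of the primary benzylic alcohol under near-neutral conditions that spare the acetonide; no stereocenter is touched.

**Coupling and deprotection**

Step 14
Reactants: 17 hydroxy lactone (fragment A); 34 benzylic bromide (fragment B)
Product: 35 (3R,4R)-3-{[4-(benzyloxy)-3-[(4S,5S)-4-[4-(benzyloxy)-3-methoxyphenyl]-2,2-dimethyl-1,3-dioxan-5-yl]-5-methoxyphenyl]methyl}-4-{[(2S,3R)-2-[4-(benzyloxy)-3-methoxyphenyl]-3-(hydroxymethyl)-7-methoxy-2,3-dihydro-1-benzofuran-5-yl]methyl}oxolan-2-one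
Conditions: LiN(SiMe3)2 (2.1 equiv), THF, −78 °C, 1 h; then 34 (1.1 equiv), −78 to −30 °C; NH4Cl quench
Reagents that add atoms: none
Why: Alkylation of the lactone lithium enolate (the remote lithium alkoxide is not benzylated at low temperature, as in Fráter–Seebach dianion alkylations) takes place anti to the C4 substituent and gives the 3,4-trans lactone with C3 as R.

Step 15
Reactants: 35 coupled acetonide
Product: 36 (3R,4R)-3-{[4-(benzyloxy)-3-[(1S,2S)-1-[4-(benzyloxy)-3-methoxyphenyl]-1,3-dihydroxypropan-2-yl]-5-methoxyphenyl]methyl}-4-{[(2S,3R)-2-[4-(benzyloxy)-3-methoxyphenyl]-3-(hydroxymethyl)-7-methoxy-2,3-dihydro-1-benzofuran-5-yl]methyl}oxolan-2-one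
Conditions: AcOH/THF/H2O 3:1:1, 45 °C
Reagents that add atoms: none
Why: Mild aqueous acid hydrolyses the acetonide while all phenols are still benzylated, so the ortho phenol cannot close onto the benzylic alcohol (acetal hydrolysis); stereocenters unchanged.

Step 16
Reactants: 36 tris(benzyl ether)
Product: 37 target, (3R,4R)-3-{[3-[(1S,2S)-1,3-dihydroxy-1-(4-hydroxy-3-methoxyphenyl)propan-2-yl]-4-hydroxy-5-methoxyphenyl]methyl}-4-{[(2S,3R)-2-(4-hydroxy-3-methoxyphenyl)-3-(hydroxymethyl)-7-methoxy-2,3-dihydro-1-benzofuran-5-yl]methyl}oxolan-2-one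
Conditions: H2 (1 atm), 10% Pd/C, EtOAc/EtOH, rt; filter; no acid in work-up
Reagents that add atoms: none
Why: Hydrogenolysis of the three aryl benzyl ethers on Pd/C under neutral conditions is much faster than cleavage of the cyclic benzylic ether or the benzylic alcohol; stereocenters unchanged.

**Compound list**

1 | 3-(4-hydroxy-3-methoxyphenyl)propan-1-ol (dihydroconiferyl alcohol) | COc1cc(CCCO)ccc1O | starting material
2 | N-iodosuccinimide | O=C1CCC(=O)N1I | starting material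
3 | 4-(benzyloxy)-3-methoxybenzyl chloride | COc1cc(CCl)ccc1OCc1ccccc1 | starting material
4 | 3-(4-hydroxy-3-iodo-5-methoxyphenyl)propan-1-ol | COc1cc(CCCO)cc(I)c1O | intermediate (not isolated)
5 | 3-[4-{[4-(benzyloxy)-3-methoxyphenyl]methoxy}-3-iodo-5-methoxyphenyl]propan-1-ol | COc1cc(CCCO)cc(I)c1OCc1ccc(OCc2ccccc2)c(OC)c1 | intermediate
6 | ethyl diazoacetate | CCOC(=O)C=[N+]=[N-] | starting material
7 | ethyl 2-[2-{[4-(benzyloxy)-3-methoxyphenyl]methoxy}-5-(3-hydroxypropyl)-3-methoxyphenyl]-2-diazoacetate | CCOC(=O)C(=[N+]=[N-])c1cc(CCCO)cc(OC)c1OCc1ccc(OCc2ccccc2)c(OC)c1 | intermediate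
8 | glyoxylic acid chloride p-toluenesulfonylhydrazone | Cc1ccc(cc1)S(=O)(=O)NN=CC(Cl)=O | starting material
9 | 2-(tosylhydrazinylidene)acetate ester of the primary alcohol of 7 | CCOC(=O)C(=[N+]=[N-])c1cc(CCCOC(=O)C=NNS(=O)(=O)c2ccc(C)cc2)cc(OC)c1OCc1ccc(OCc2ccccc2)c(OC)c1 | intermediate (not isolated)
10 | 3-[4-{[4-(benzyloxy)-3-methoxyphenyl]methoxy}-3-(1-diazo-2-ethoxy-2-oxoethyl)-5-methoxyphenyl]propyl 2-diazoacetate | CCOC(=O)C(=[N+]=[N-])c1cc(CCCOC(=O)C=[N+]=[N-])cc(OC)c1OCc1ccc(OCc2ccccc2)c(OC)c1 | intermediate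
11 | ethyl 2-[2-{[4-(benzyloxy)-3-methoxyphenyl]methoxy}-3-methoxy-5-{[(3R)-5-oxooxolan-3-yl]methyl}phenyl]-2-diazoacetate | CCOC(=O)C(=[N+]=[N-])c1cc(C[C@H]2COC(=O)C2)cc(OC)c1OCc1ccc(OCc2ccccc2)c(OC)c1 | intermediate (not isolated)
12 | ethyl (2S,3R)-2-[4-(benzyloxy)-3-methoxyphenyl]-7-methoxy-5-{[(3R)-5-oxooxolan-3-yl]methyl}-2,3-dihydro-1-benzofuran-3-carboxylate (cis) | O=C1OC[C@@H](C1)Cc1cc(OC)c2c(c1)[C@@H](C(=O)OCC)[C@@H](c1ccc(OCc3ccccc3)c(OC)c1)O2 | intermediate
13 | lithium hydroxide | [Li+].[OH-] | starting material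
14 | ethyl (2S,3S) trans epimer of 12 | O=C1OC[C@@H](C1)Cc1cc(OC)c2c(c1)[C@H](C(=O)OCC)[C@@H](c1ccc(OCc3ccccc3)c(OC)c1)O2 | intermediate (not isolated)
15 | dilithium (2S,3S)-2-[4-(benzyloxy)-3-methoxyphenyl]-5-[(2R)-3-carboxylato-2-(hydroxymethyl)propyl]-7-methoxy-2,3-dihydro-1-benzofuran-3-carboxylate | [Li+].[Li+].OC[C@@H](CC([O-])=O)Cc1cc(OC)c2c(c1)[C@H](C([O-])=O)[C@@H](c1ccc(OCc3ccccc3)c(OC)c1)O2 | intermediate (not isolated)
16 | (2S,3S)-2-[4-(benzyloxy)-3-methoxyphenyl]-7-methoxy-5-{[(3R)-5-oxooxolan-3-yl]methyl}-2,3-dihydro-1-benzofuran-3-carboxylic acid | O=C1OC[C@@H](C1)Cc1cc(OC)c2c(c1)[C@H](C(O)=O)[C@@H](c1ccc(OCc3ccccc3)c(OC)c1)O2 | intermediate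
17 | (4R)-4-{[(2S,3R)-2-[4-(benzyloxy)-3-methoxyphenyl]-3-(hydroxymethyl)-7-methoxy-2,3-dihydro-1-benzofuran-5-yl]methyl}oxolan-2-one | O=C1OC[C@@H](C1)Cc1cc(OC)c2c(c1)[C@H](CO)[C@@H](c1ccc(OCc3ccccc3)c(OC)c1)O2 | intermediate
18 | methyl 4-hydroxy-3-methoxybenzoate (methyl vanillate) | COC(=O)c1ccc(O)c(OC)c1 | starting material
19 | benzyl bromide | BrCc1ccccc1 | starting material
20 | methyl 4-hydroxy-3-iodo-5-methoxybenzoate | COC(=O)c1cc(I)c(O)c(OC)c1 | intermediate (not isolated)
21 | methyl 4-(benzyloxy)-3-iodo-5-methoxybenzoate | COC(=O)c1cc(I)c(OCc2ccccc2)c(OC)c1 | intermediate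
22 | (2-tert-butoxy-2-oxoethyl)zinc bromide | CC(C)(C)OC(=O)C[Zn]Br | starting material
23 | methyl 4-(benzyloxy)-3-(2-tert-butoxy-2-oxoethyl)-5-methoxybenzoate | COC(=O)c1cc(CC(=O)OC(C)(C)C)c(OCc2ccccc2)c(OC)c1 | intermediate
24 | (4S)-4-benzyl-1,3-oxazolidin-2-one | O=C1OC[C@H](Cc2ccccc2)N1 | starting material
25 | methyl 4-(benzyloxy)-3-(2-chloro-2-oxoethyl)-5-methoxybenzoate | COC(=O)c1cc(CC(Cl)=O)c(OCc2ccccc2)c(OC)c1 | intermediate (not isolated)
26 | methyl 4-(benzyloxy)-3-{2-[(4S)-4-benzyl-2-oxo-1,3-oxazolidin-3-yl]-2-oxoethyl}-5-methoxybenzoate | COC(=O)c1cc(CC(=O)N2[C@@H](Cc3ccccc3)COC2=O)c(OCc2ccccc2)c(OC)c1 | intermediate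
27 | 4-(benzyloxy)-3-methoxybenzaldehyde | COc1cc(C=O)ccc1OCc1ccccc1 | starting material
28 | O-trimethylsilyl ether of 29 | COc1cc([C@@H](O[Si](C)(C)C)[C@H](C(=O)N2[C@@H](Cc3ccccc3)COC2=O)c2cc(C(=O)OC)cc(OC)c2OCc2ccccc2)ccc1OCc1ccccc1 | intermediate (not isolated)
29 | methyl 4-(benzyloxy)-3-[(2R,3S)-1-[(4S)-4-benzyl-2-oxo-1,3-oxazolidin-3-yl]-3-[4-(benzyloxy)-3-methoxyphenyl]-3-hydroxy-1-oxopropan-2-yl]-5-methoxybenzoate | COc1cc([C@@H](O)[C@H](C(=O)N2[C@@H](Cc3ccccc3)COC2=O)c2cc(C(=O)OC)cc(OC)c2OCc2ccccc2)ccc1OCc1ccccc1 | intermediate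
30 | (1S,2S)-1-[4-(benzyloxy)-3-methoxyphenyl]-2-[2-(benzyloxy)-5-(hydroxymethyl)-3-methoxyphenyl]propane-1,3-diol | COc1cc([C@@H](O)[C@H](CO)c2cc(CO)cc(OC)c2OCc2ccccc2)ccc1OCc1ccccc1 | intermediate
31 | 2,2-dimethoxypropane | COC(C)(C)OC | starting material
32 | {4-(benzyloxy)-3-[(4S,5S)-4-[4-(benzyloxy)-3-methoxyphenyl]-2,2-dimethyl-1,3-dioxan-5-yl]-5-methoxyphenyl}methanol | COc1cc([C@@H](OC(C)(C)OC5)[C@H]5c2cc(CO)cc(OC)c2OCc2ccccc2)ccc1OCc1ccccc1 | intermediate
33 | carbon tetrabromide | BrC(Br)(Br)Br | starting material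
34 | (4S,5S)-5-[2-(benzyloxy)-5-(bromomethyl)-3-methoxyphenyl]-4-[4-(benzyloxy)-3-methoxyphenyl]-2,2-dimethyl-1,3-dioxane | COc1cc([C@@H](OC(C)(C)OC5)[C@H]5c2cc(CBr)cc(OC)c2OCc2ccccc2)ccc1OCc1ccccc1 | intermediate
35 | coupled tris(benzyl ether) acetonide, (3R,4R)-lactone (name in step 14) | COc1cc([C@@H](OC(C)(C)OC5)[C@H]5c2cc(C[C@H]3C(=O)OC[C@@H]3Cc3cc(OC)c4c(c3)[C@H](CO)[C@@H](c3ccc(OCc6ccccc6)c(OC)c3)O4)cc(OC)c2OCc2ccccc2)ccc1OCc1ccccc1 | intermediate
36 | tris(benzyl ether) of the target (name in step 15) | COc1cc([C@@H](O)[C@H](CO)c2cc(C[C@H]3C(=O)OC[C@@H]3Cc3cc(OC)c4c(c3)[C@H](CO)[C@@H](c3ccc(OCc6ccccc6)c(OC)c3)O4)cc(OC)c2OCc2ccccc2)ccc1OCc1ccccc1 | intermediate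
37 | CNP0186558.2 (name in step 16) | COc1cc([C@@H](O)[C@H](CO)c2cc(C[C@H]3C(=O)OC[C@@H]3Cc3cc(OC)c4c(c3)[C@H](CO)[C@@H](c3ccc(O)c(OC)c3)O4)cc(OC)c2O)ccc1O | target

**Totals**
Total step count: 16 (steps 1, 7 and 9 are two-stage operations without isolation of the intermediate).
Longest linear sequence: 10 steps (steps 7 to 16); fragment A contributes 6 steps before the coupling.

**Three steps most likely to fail**

Step 4 (double insertion in one flask). The danger is cross-talk: the second diazo group or the first catalyst may disturb either insertion, or the carboxylate catalyst may give low selectivity in the mixed medium. The fallback sets out from 5 and comes back at 12, and never has two diazo groups in one molecule. Alcohol 5 is treated with 8 (PhNMe2, then Et3N), passing through 3-[4-{[4-(benzyloxy)-3-methoxyphenyl]methoxy}-3-iodo-5-methoxyphenyl]propyl 2-(tosylhydrazinylidene)acetate F1, to give the 3-arylpropyl diazoacetate F2. Rh2(4R-MPPIM)4 in refluxing CH2Cl2 then closes the lactone alone to give (4R)-4-[(4-{[4-(benzyloxy)-3-methoxyphenyl]methoxy}-3-iodo-5-methoxyphenyl)methyl]oxolan-2-one F3. Coupling of F3 with 6 under the conditions of step 2 gives 11, now isolated, and a separate run with Rh2(R-PTTL)4 in pure toluene at −78 °C gives 12. This costs two extra steps.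

Step 2 (palladium coupling of ethyl diazoacetate with an ortho-alkoxy aryl iodide). Low conversion or loss of the diazo group is possible. The fallback sets out from 5 and comes back at 7. Negishi coupling of 5 with the Reformatsky reagent from ethyl bromoacetate (2.5 equiv, Pd(dba)2/XPhos, THF) gives ethyl 2-[2-{[4-(benzyloxy)-3-methoxyphenyl]methoxy}-5-(3-hydroxypropyl)-3-methoxyphenyl]acetate F4. Regitz diazo transfer (4-acetamidobenzenesulfonyl azide, DBU, MeCN) then gives 7.

Step 10 (anti-aldol of an N-arylacetyl imide with an electron-rich aldehyde). Turnover or the anti:syn ratio may be poor. The fallback sets out from 23 and comes back at 30, using reagent control on the ester instead of an auxiliary. The tert-butyl ester 23 is enolised with Corey's chiral 2-bromo-4,5-diphenyl-1,3-bis(p-tolylsulfonyl)-1,3,2-diazaborolidine (the enantiomer that gives the 2R,3S product) and Et3N in toluene/hexane at −78 °C, then treated with 27. This gives tert-butyl (2R,3S)-2-[2-(benzyloxy)-3-methoxy-5-(methoxycarbonyl)phenyl]-3-[4-(benzyloxy)-3-methoxyphenyl]-3-hydroxypropanoate F5. LiAlH4 (THF, 0 °C) reduces both esters of F5 to triol 30, which saves one step.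

**Further compounds**

F1 | step 4 | 3-[4-{[4-(benzyloxy)-3-methoxyphenyl]methoxy}-3-iodo-5-methoxyphenyl]propyl 2-(tosylhydrazinylidene)acetate | COc1cc(CCCOC(=O)C=NNS(=O)(=O)c2ccc(C)cc2)cc(I)c1OCc1ccc(OCc2ccccc2)c(OC)c1
F2 | step 4 | 3-[4-{[4-(benzyloxy)-3-methoxyphenyl]methoxy}-3-iodo-5-methoxyphenyl]propyl 2-diazoacetate | COc1cc(CCCOC(=O)C=[N+]=[N-])cc(I)c1OCc1ccc(OCc2ccccc2)c(OC)c1
F3 | step 4 | (4R)-4-[(4-{[4-(benzyloxy)-3-methoxyphenyl]methoxy}-3-iodo-5-methoxyphenyl)methyl]oxolan-2-one | COc1cc(C[C@H]2COC(=O)C2)cc(I)c1OCc1ccc(OCc2ccccc2)c(OC)c1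
F4 | step 2 | ethyl 2-[2-{[4-(benzyloxy)-3-methoxyphenyl]methoxy}-5-(3-hydroxypropyl)-3-methoxyphenyl]acetate | CCOC(=O)Cc1cc(CCCO)cc(OC)c1OCc1ccc(OCc2ccccc2)c(OC)c1
F5 | step 10 | tert-butyl (2R,3S)-2-[2-(benzyloxy)-3-methoxy-5-(methoxycarbonyl)phenyl]-3-[4-(benzyloxy)-3-methoxyphenyl]-3-hydroxypropanoate | COc1cc([C@@H](O)[C@H](C(=O)OC(C)(C)C)c2cc(C(=O)OC)cc(OC)c2OCc2ccccc2)ccc1OCc1ccccc1
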